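**Retrosynthetic overview**

1. The strategy rests on C13, a secondary carbinol whose two carbon neighbours, C12 (long chain) and C14 (propyl end), are both unbranched CH2 groups that no reagent can tell apart by size. The only ring, the benzene ring of the acylphloroglucinol, is bought intact, so no ring is formed.
2. Key disconnection: C13–C14 and C11–C12 together. C12/C13 come from vinyllithium, C14–C16 from a propylboronate and C1–C11 from an (E)-alkenyl bromide, joined by a Pd/Mandyphos conjunctive coupling that leaves boron on C13. The C–B bond is then oxidised to C–O with retention.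
3. Alkenyl bromide: the C1–aryl bond comes from an aryl Grignard reagent and a Weinreb amide. The C11–Br bond is made first, on the arene-free undecenoyl amide (cross-metathesis with a vinylboronate, then ipso-bromination), because Br+ would attack C3/C5 of a tris(benzyloxy)aryl ketone.
4. End: one hydrogenation saturates C10=C11 and frees the three phenols.

Key step: step 8

Remark on the chemistry: the antipode of the Mandyphos ligand is taken to be the one that places palladium on the Si face of C13 of the vinyl ate complex. This is to be confirmed on the first run (Mosher ester of a sample of 16); the other antipode would be used otherwise, with no other change.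

**Route**

Step 1
Reactants: 1 undec-10-enoyl chloride
Product: 2 N-methoxy-N-methylundec-10-enamide
Conditions: MeNHOMe·HCl, K2CO3, CH2Cl2/H2O, 0 °C → rt
Reagents that add atoms: N,O-dimethylhydroxylamine hydrochloride, CNOC.Cl
Why: Schotten–Baumann N-acylation (nucleophilic acyl substitution) by the acid chloride is fast under biphasic carbonate conditions, leaves the terminal alkene untouched and gives the Weinreb amide that will later accept exactly one aryl nucleophile.

Step 2
Reactants: 2 N-methoxy-N-methylundec-10-enamide; 3 2-ethenyl-4,4,5,5-tetramethyl-1,3,2-dioxaborolane (vinylboronic acid pinacol ester)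
Product: 4 (E)-N-methoxy-N-methyl-11-(4,4,5,5-tetramethyl-1,3,2-dioxaborolan-2-yl)undec-10-enamide
Conditions: second-generation Grubbs catalyst (H2IMes)(PCy3)Cl2Ru=CHPh (3 mol%), 3 (2 equiv), CH2Cl2, 40 °C
Reagents that add atoms: none
Why: Ruthenium-catalysed olefin cross-metathesis of an unhindered terminal alkene with a slowly homodimerising vinylboronate should give the alkenylboronate with high E selectivity because of the bulky pinacolboryl group, with ethene loss driving the exchange and the remote amide tolerated.

Step 3
Reactants: 4 (E)-N-methoxy-N-methyl-11-(4,4,5,5-tetramethyl-1,3,2-dioxaborolan-2-yl)undec-10-enamide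
Product: 5 [(1E)-11-[methoxy(methyl)amino]-11-oxoundec-1-en-1-yl]boronic acid
Conditions: NaIO4, NH4OAc, acetone/H2O, rt
Reagents that add atoms: water, O
Why: Oxidative cleavage of the pinacol ester: the pinacol released in the hydrolysis equilibrium is destroyed by periodate (glycol cleavage to acetone), which pulls the ester over to the boronic acid without touching the alkene or its E geometry.

Step 4
Reactants: 5 [(1E)-11-[methoxy(methyl)amino]-11-oxoundec-1-en-1-yl]boronic acid
Product: 6 (E)-11-bromo-N-methoxy-N-methylundec-10-enamide
Conditions: NBS (1.1 equiv), MeCN, 0 °C → rt, dark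
Reagents that add atoms: N-bromosuccinimide, O=C1CCC(=O)N1Br
Why: Halodeboronation of an alkenylboronic acid with an N-halosuccinimide (Petasis-type ipso-substitution): Br+ attacks the boron-bearing C11, the developing C10 cation is stabilised by the C–B bond and boron leaves with retention to give the E bromide, and at this stage no electron-rich arene is present to compete for Br+.

Step 5
Reactants: 7 1,3,5-tris(benzyloxy)benzene
Product: 8 2-bromo-1,3,5-tris(benzyloxy)benzene
Conditions: NBS (1.0 equiv), CH2Cl2, −20 °C → 0 °C
Reagents that add atoms: N-bromosuccinimide, O=C1CCC(=O)N1Br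
Why: Electrophilic aromatic bromination of a ring whose three free positions are equivalent and strongly activated, so one equivalent of NBS at low temperature should stop at the monobromide.

Step 6
Reactants: 8 2-bromo-1,3,5-tris(benzyloxy)benzene; 6 (E)-11-bromo-N-methoxy-N-methylundec-10-enamide
Product: 10 (E)-11-bromo-1-[2,4,6-tris(benzyloxy)phenyl]undec-10-en-1-one, via 2,4,6-tris(benzyloxy)phenylmagnesium bromide 9 (not isolated)
Conditions: Mg turnings (I2-activated), THF, 50 °C; then 6, THF, 0 °C → rt; 1 M HCl work-up
Reagents that add atoms: magnesium, [Mg] (held only in intermediate 9; no reagent atom remains in 10)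
Why: Magnesium insertion gives the aryl Grignard reagent, which adds once to the Weinreb amide (Weinreb ketone synthesis) because the chelated tetrahedral magnesium adduct survives until work-up, and an aryl Grignard reagent neither exchanges with nor deprotonates the alkenyl bromide as an aryllithium might.

Step 7
Reactants: 11 tetravinylstannane
Product: 12 vinyllithium
Conditions: n-BuLi (hexanes), pentane, rt; solid filtered, washed with pentane, dissolved in THF, titrated
Reagents that add atoms: n-butyllithium, [Li]CCCC
Why: Tin–lithium exchange (transmetallation): vinyllithium precipitates from pentane while Bu4Sn stays dissolved, giving the halide-free reagent that the coupling requires.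

Step 8
Reactants: 13 4,4,5,5-tetramethyl-2-propyl-1,3,2-dioxaborolane (propylboronic acid pinacol ester); 12 vinyllithium; 10 (E)-11-bromo-1-[2,4,6-tris(benzyloxy)phenyl]undec-10-en-1-one
Product: 15 (S,E)-13-(4,4,5,5-tetramethyl-1,3,2-dioxaborolan-2-yl)-1-[2,4,6-tris(benzyloxy)phenyl]hexadec-10-en-1-one, via lithium pinacolato(propyl)(vinyl)borate 14 (not isolated)
Conditions: 13 (slight excess), 12, THF, 0 °C → rt; then Pd(OAc)2 (2 mol%), Mandyphos ligand 1,1'-bis[bis(4-methoxy-3,5-dimethylphenyl)phosphino]-2,2'-bis[(dimethylamino)(phenyl)methyl]ferrocene (2.4 mol%, antipode giving S), KOTf (CF3SO3K, 2 equiv), 10 (limiting), THF, 60 °C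
Reagents that add atoms: none
Why: Vinyllithium 12 adds to boron of 13 to give the tetracoordinate ate complex 14; zerovalent palladium formed in situ inserts into the C11–Br bond of 10, KOTf removes bromide so that the divalent alkenylpalladium is cationic, this metal binds the vinyl π bond of 14 and provokes the 1,2-shift of propyl from boron to C13 anti to palladium while C12 becomes bound to palladium, and reductive elimination joins C12 to C11 with the E alkene retained. This is the palladium-catalysed enantioselective conjunctive cross-coupling of vinylboron ate complexes with C(sp2) electrophiles, used here with an alkyl migrating group and an (E)-alkenyl bromide. No ring is closed. C13 is the only new stereocentre and is controlled by the chiral diphosphine alone, which decides the vinyl face that palladium occupies: with palladium on the Si face of C13 (C12 > B > H) propyl enters on the Re face and the boronate is S, so the near identity of the C12 and C14 arms plays no part. The step needs the metallate shift to outrun direct transmetallation of propyl or vinyl to palladium (Suzuki-type products), which the wide-bite-angle ligand, the halide-free cationic palladium and the pinacol ester secure. It also needs the ketone to stay untouched, which follows from the absence of free vinyllithium, the non-basic ate complex and the two benzyloxy groups flanking the carbonyl.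

Step 9
Reactants: 15 (S,E)-13-(4,4,5,5-tetramethyl-1,3,2-dioxaborolan-2-yl)-1-[2,4,6-tris(benzyloxy)phenyl]hexadec-10-en-1-one
Product: 16 (S,E)-13-hydroxy-1-[2,4,6-tris(benzyloxy)phenyl]hexadec-10-en-1-one
Conditions: 30% H2O2, 3 M NaOH, THF, 0 °C → rt
Reagents that add atoms: hydrogen peroxide, OO
Why: Oxidation of the secondary alkylboronate with alkaline hydrogen peroxide: hydroperoxide adds to boron and C13 shifts from boron to oxygen with retention, so the S boronate gives the S carbinol, while the hindered aryl ketone, the alkene and the benzyl ethers are inert to cold alkaline peroxide.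

Step 10
Reactants: 16 (S,E)-13-hydroxy-1-[2,4,6-tris(benzyloxy)phenyl]hexadec-10-en-1-one
Product: 17 (S)-13-hydroxy-1-(2,4,6-trihydroxyphenyl)hexadecan-1-one
Conditions: H2 (1 atm), 10% Pd/C, EtOAc/MeOH, rt, stopped when uptake ends
Reagents that add atoms: none
Why: Heterogeneous hydrogenation over palladium saturates the C10–C11 alkene and hydrogenolyses the three aryl benzyl ethers in one operation; C13 is neither allylic nor benzylic and keeps its configuration, and the ketone, once flanked by two hydrogen-bonding ortho phenols, should resist reduction at 1 atm.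

**Compound list**

1 | undec-10-enoyl chloride | C=CCCCCCCCCC(=O)Cl | starting material
2 | N-methoxy-N-methylundec-10-enamide | C=CCCCCCCCCC(=O)N(C)OC | intermediate
3 | 2-ethenyl-4,4,5,5-tetramethyl-1,3,2-dioxaborolane | C=CB1OC(C)(C)C(C)(C)O1 | starting material
4 | (E)-N-methoxy-N-methyl-11-(4,4,5,5-tetramethyl-1,3,2-dioxaborolan-2-yl)undec-10-enamide | CON(C)C(=O)CCCCCCCC/C=C/B1OC(C)(C)C(C)(C)O1 | intermediate
5 | [(1E)-11-[methoxy(methyl)amino]-11-oxoundec-1-en-1-yl]boronic acid | CON(C)C(=O)CCCCCCCC/C=C/B(O)O | intermediate
6 | (E)-11-bromo-N-methoxy-N-methylundec-10-enamide | CON(C)C(=O)CCCCCCCC/C=C/Br | intermediate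
7 | 1,3,5-tris(benzyloxy)benzene | c1c(OCc2ccccc2)cc(OCc2ccccc2)cc1OCc1ccccc1 | starting material
8 | 2-bromo-1,3,5-tris(benzyloxy)benzene | Brc1c(OCc2ccccc2)cc(OCc2ccccc2)cc1OCc1ccccc1 | intermediate
9 | 2,4,6-tris(benzyloxy)phenylmagnesium bromide | Br[Mg]c1c(OCc2ccccc2)cc(OCc2ccccc2)cc1OCc1ccccc1 | intermediate (not isolated)
10 | (E)-11-bromo-1-[2,4,6-tris(benzyloxy)phenyl]undec-10-en-1-one | Br/C=C/CCCCCCCCC(=O)c1c(OCc2ccccc2)cc(OCc2ccccc2)cc1OCc1ccccc1 | intermediate
11 | tetravinylstannane | C=C[Sn](C=C)(C=C)C=C | starting material
12 | vinyllithium | [Li]C=C | intermediate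
13 | 4,4,5,5-tetramethyl-2-propyl-1,3,2-dioxaborolane | CCCB1OC(C)(C)C(C)(C)O1 | starting material
14 | lithium pinacolato(propyl)(vinyl)borate | [Li+].CCC[B-]1(C=C)OC(C)(C)C(C)(C)O1 | intermediate (not isolated)
15 | (S,E)-13-(4,4,5,5-tetramethyl-1,3,2-dioxaborolan-2-yl)-1-[2,4,6-tris(benzyloxy)phenyl]hexadec-10-en-1-one | CCC[C@H](B1OC(C)(C)C(C)(C)O1)C/C=C/CCCCCCCCC(=O)c1c(OCc2ccccc2)cc(OCc2ccccc2)cc1OCc1ccccc1 | intermediate
16 | (S,E)-13-hydroxy-1-[2,4,6-tris(benzyloxy)phenyl]hexadec-10-en-1-one | CCC[C@H](O)C/C=C/CCCCCCCCC(=O)c1c(OCc2ccccc2)cc(OCc2ccccc2)cc1OCc1ccccc1 | intermediate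
17 | (S)-13-hydroxy-1-(2,4,6-trihydroxyphenyl)hexadecan-1-one | CCC[C@H](O)CCCCCCCCCCCC(=O)c1c(O)cc(O)cc1O | target

**Step count**

Total: 10 steps. Longest linear sequence: 8 steps (1, 2, 3, 4, 6, 8, 9, 10); steps 5 and 7 are side branches.

**Steps most likely to fail**

Step 8. The coupling may suffer from poor face selectivity at the vinyl unit, or direct transmetallation of propyl or vinyl to palladium may outrun the metallate shift. In that case C13 would be bought instead of made. The fallback sets out from 2 and 9 and comes back at 16. (S)-2-propyloxirane F1, purchased as the single enantiomer, would be opened at its CH2 terminus by vinylmagnesium bromide (C=C[Mg]Br) with catalytic CuI in THF at −30 °C to give (S)-hept-1-en-4-ol F2; the stereocentre is not touched. Weinreb amide 2 and Grignard reagent 9 would give 1-[2,4,6-tris(benzyloxy)phenyl]undec-10-en-1-one F3 under the conditions of step 6. Cross-metathesis of F3 with an excess of F2 (second-generation Hoveyda–Grubbs catalyst (H2IMes)Cl2Ru=CH(2-iPrOC6H4), CH2Cl2, 40 °C) should then give 16, accompanied by some (S,Z)-13-hydroxy-1-[2,4,6-tris(benzyloxy)phenyl]hexadec-10-en-1-one F4. Both isomers converge in step 10, where the alkene geometry disappears.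

Step 6. Acyl substitution at the Weinreb amide by the doubly ortho-substituted aryl nucleophile may be slow, or the Grignard reagent may act as a base and strip the N-methoxy group. The C1–aryl bond would then be made at the aldehyde oxidation level. The fallback sets out from 6 and 9 and comes back at 10. iBu2AlH (THF, −78 °C) would reduce 6 to (E)-11-bromoundec-10-enal F5. Reagent 9 should add to this far more electrophilic carbonyl (−78 °C → 0 °C) to give racemic (E)-11-bromo-1-[2,4,6-tris(benzyloxy)phenyl]undec-10-en-1-ol F6. Dess–Martin periodinane (CH2Cl2, NaHCO3, rt) would oxidise F6 to 10, which removes the carbinol centre.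

Step 4. Bromodeboronation may erode the alkene geometry or stop at bromine-addition products. Boron would then be left out altogether. The fallback sets out from 2 and comes back at 6. Ozonolysis of 2 (O3, CH2Cl2, −78 °C; PPh3) would give N-methoxy-N-methyl-10-oxodecanamide F7. Takai–Utimoto olefination (CHBr3, CrBr2, THF, 0 °C → rt), which is selective for aldehydes over amides and favours the E alkenyl halide, should then give 6.

Further compounds
F1 | step 8 | (S)-2-propyloxirane | CCC[C@H]1CO1
F2 | step 8 | (S)-hept-1-en-4-ol | CCC[C@H](O)CC=C
F3 | step 8 | 1-[2,4,6-tris(benzyloxy)phenyl]undec-10-en-1-one | C=CCCCCCCCCC(=O)c1c(OCc2ccccc2)cc(OCc2ccccc2)cc1OCc1ccccc1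
F4 | step 8 | (S,Z)-13-hydroxy-1-[2,4,6-tris(benzyloxy)phenyl]hexadec-10-en-1-one | CCC[C@H](O)C/C=C\CCCCCCCCC(=O)c1c(OCc2ccccc2)cc(OCc2ccccc2)cc1OCc1ccccc1
F5 | step 6 | (E)-11-bromoundec-10-enal | O=CCCCCCCCC/C=C/Br
F6 | step 6 | (E)-11-bromo-1-[2,4,6-tris(benzyloxy)phenyl]undec-10-en-1-ol | OC(CCCCCCCC/C=C/Br)c1c(OCc2ccccc2)cc(OCc2ccccc2)cc1OCc1ccccc1
F7 | step 4 | N-methoxy-N-methyl-10-oxodecanamide | CON(C)C(=O)CCCCCCCCC=O
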